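**Retrosynthetic overview**
1. Target ⇒ its 4'-acetate ⇒ (Mitsunobu O-prenylation) 7-OH/4'-OAc flavone ⇒ (regioselective 7-deacetylation) 7,4'-diacetate ⇒ 7,4'-dibenzyl ether. The prenyl ether is sensitive to acid, oxidants and H2, so it goes on second to last.
2. 3-OMe ⇒ O-methylation of the flavonol ⇒ C3 hydroxylation of the flavone (DMDO epoxidation, then acid opening).
3. Ring C (the 4-pyranone) is the only ring built, by I2/DMSO oxidative cyclisation of a 2'-hydroxychalcone. Rings A and B are bought as arenes.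
4. Key C–C bond (chalcone Cα–Cβ, which becomes C3–C2 of the flavone) ⇒ Claisen–Schmidt aldol condensation of 4-benzyloxy-2-hydroxy-3,6-dimethoxyacetophenone with O-benzylvanillin.
5. Acetophenone ⇒ Hoesch acylation of symmetric 2,5-dimethoxyresorcinol ⇒ Baeyer–Villiger oxidation and methylation of 2,6-dibenzyloxy-4-methoxybenzaldehyde ⇒ 2,4,6-trimethoxybenzaldehyde.

Assumption: the target SMILES has no stereocentre and no E/Z-capable double bond (the prenyl alkene carries two methyl groups). It is therefore achiral and needs no enantiocontrol. Racemic stereocentres occur only in the transient intermediates 12 and 15 and are erased in the same flask.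

**Step 1**
Reactants: 1 2,4,6-trimethoxybenzaldehyde
Product: 2 2,6-dihydroxy-4-methoxybenzaldehyde
Conditions: AlCl3 (4 equiv), CH2Cl2, 0 °C → reflux, 16 h; ice/2 M HCl
Reagents that add atoms: none
Why: In this chelation-controlled Lewis-acid ether cleavage, aluminium bound to the formyl oxygen activates only the two ortho methoxy groups for SN2 demethylation by chloride, while the para methoxy group cannot chelate and survives.

**Step 2**
Reactants: 2 2,6-dihydroxy-4-methoxybenzaldehyde
Product: 3 2,6-bis(benzyloxy)-4-methoxybenzaldehyde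
Conditions: BnBr (2.5 equiv), K2CO3 (3 equiv), DMF, 70 °C, 6 h
Reagents that add atoms: benzyl bromide BrCc1ccccc1
Why: Williamson ether synthesis in warm DMF breaks the OH···O=C hydrogen bonds, so both phenoxides are O-benzylated.

**Step 3**
Reactants: 3 2,6-bis(benzyloxy)-4-methoxybenzaldehyde
Product: 5 2,6-bis(benzyloxy)-4-methoxyphenol, via aryl formate 4 (not isolated)
Conditions: mCPBA (1.3 equiv), CH2Cl2, 0 °C → rt; aq. NaHCO3/Na2S2O3 wash; then K2CO3 (cat.), MeOH, N2, rt
Reagents that add atoms: mCPBA O=C(OO)c1cccc(Cl)c1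
Why: In this Baeyer–Villiger (Dakin-type) oxidation the very electron-rich 2,4,6-trialkoxyaryl group migrates in preference to hydride, and the resulting formate is removed by mild methanolysis.

**Step 4**
Reactants: 5 2,6-bis(benzyloxy)-4-methoxyphenol
Product: 6 1,3-bis(benzyloxy)-2,5-dimethoxybenzene
Conditions: MeI (2 equiv), K2CO3 (2 equiv), acetone, reflux, 8 h
Reagents that add atoms: iodomethane CI
Why: Williamson O-methylation of the only free phenol installs the future 8-OMe group between the two benzyl ethers.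

**Step 5**
Reactants: 6 1,3-bis(benzyloxy)-2,5-dimethoxybenzene
Product: 7 2,5-dimethoxybenzene-1,3-diol
Conditions: H2 (1 atm), 10% Pd/C, EtOAc–MeOH, rt
Reagents that add atoms: none
Why: Catalytic hydrogenolysis cleaves both aryl benzyl ethers and leaves the methyl ethers untouched.

**Step 6**
Reactants: 7 2,5-dimethoxybenzene-1,3-diol
Product: 9 1-(2,4-dihydroxy-3,6-dimethoxyphenyl)ethan-1-one, via ketiminium chloride 8 (not isolated)
Conditions: MeCN (2 equiv), ZnCl2 (0.5 equiv), HCl (g), Et2O, 0 °C, 24 h; decant; H2O, reflux, 1 h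
Reagents that add atoms: acetonitrile CC#N; water O; hydrogen chloride Cl (remains only as the counter-ion of 8)
Why: In this Houben–Hoesch acylation the symmetric phloroglucinol-type ring has only one kind of C–H, and the ketiminium salt deactivates the ring, so a single mono-acylated regioisomer forms.

**Step 7**
Reactants: 9 1-(2,4-dihydroxy-3,6-dimethoxyphenyl)ethan-1-one
Product: 10 1-[4-(benzyloxy)-2-hydroxy-3,6-dimethoxyphenyl]ethan-1-one
Conditions: BnBr (1.05 equiv), K2CO3 (1.1 equiv), acetone, reflux, 5 h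
Reagents that add atoms: benzyl bromide BrCc1ccccc1
Why: This Williamson etherification is regioselective because the 2-OH is held in a hydrogen-bond chelate with the acetyl group, so only the more acidic para 4-OH is ionised and benzylated.

**Step 8**
Reactants: 10 1-[4-(benzyloxy)-2-hydroxy-3,6-dimethoxyphenyl]ethan-1-one; 11 4-(benzyloxy)-3-methoxybenzaldehyde
Product: 13 (E)-3-[4-(benzyloxy)-3-methoxyphenyl]-1-[4-(benzyloxy)-2-hydroxy-3,6-dimethoxyphenyl]prop-2-en-1-one, via racemic aldol adduct 12 (not isolated)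
Conditions: KOH (50% aq., 10 equiv), EtOH, rt, 48 h; ice/2 M HCl
Reagents that add atoms: none
Why: In this Claisen–Schmidt crossed aldol condensation the methyl-ketone enolate adds to the non-enolisable aldehyde, and E1cB dehydration erases the racemic carbinol centre to give the conjugated E-chalcone.

**Step 9**
Reactants: 13 (E)-chalcone
Product: 14 7-(benzyloxy)-2-[4-(benzyloxy)-3-methoxyphenyl]-5,8-dimethoxy-4H-chromen-4-one
Conditions: I2 (0.1 equiv), DMSO, 125 °C, 3 h; aq. Na2S2O3
Reagents that add atoms: none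
Why: Iodine-catalysed oxidative cyclisation (oxa-Michael closure, α-iodination and HI loss, with DMSO re-oxidising HI) builds the pyranone ring, and the benzyl and methyl aryl ethers tolerate the conditions.

**Step 10**
Reactants: 14 7-(benzyloxy)-2-[4-(benzyloxy)-3-methoxyphenyl]-5,8-dimethoxy-4H-chromen-4-one
Product: 16 7-(benzyloxy)-2-[4-(benzyloxy)-3-methoxyphenyl]-3-hydroxy-5,8-dimethoxy-4H-chromen-4-one, via racemic flavone 2,3-epoxide 15 (not isolated)
Conditions: DMDO (0.07 M in acetone, 3 equiv), CH2Cl2, 0 °C → rt, 16 h; evaporate; p-TsOH·H2O (0.1 equiv), CH2Cl2, rt, 1 h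
Reagents that add atoms: dimethyldioxirane CC1(C)OO1
Why: Dioxirane epoxidation of the donor-substituted C2=C3 bond gives a racemic cis-fused epoxide, and acid opens it to the C2 oxocarbenium ion, which loses H-3 and so erases both stereocentres in the aromatic flavonol.

**Step 11**
Reactants: 16 7-(benzyloxy)-2-[4-(benzyloxy)-3-methoxyphenyl]-3-hydroxy-5,8-dimethoxy-4H-chromen-4-one
Product: 17 7-(benzyloxy)-2-[4-(benzyloxy)-3-methoxyphenyl]-3,5,8-trimethoxy-4H-chromen-4-one
Conditions: MeI (3 equiv), K2CO3 (3 equiv), acetone, reflux, 6 h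
Reagents that add atoms: iodomethane CI
Why: Williamson O-methylation can occur only at the acidic enolic 3-OH, which is the one free hydroxyl.

**Step 12**
Reactants: 17 7-(benzyloxy)-2-[4-(benzyloxy)-3-methoxyphenyl]-3,5,8-trimethoxy-4H-chromen-4-one
Product: 18 7-hydroxy-2-(4-hydroxy-3-methoxyphenyl)-3,5,8-trimethoxy-4H-chromen-4-one
Conditions: H2 (1 atm), 10% Pd/C, THF–MeOH, rt
Reagents that add atoms: none
Why: Catalytic hydrogenolysis removes both benzyl ethers, and the tetrasubstituted, aromatic-like C2=C3 bond of the chromone is not reduced at 1 atm.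

**Step 13**
Reactants: 18 7-hydroxy-2-(4-hydroxy-3-methoxyphenyl)-3,5,8-trimethoxy-4H-chromen-4-one
Product: 19 2-[4-(acetyloxy)-3-methoxyphenyl]-3,5,8-trimethoxy-4-oxo-4H-chromen-7-yl acetate
Conditions: Ac2O (4 equiv), pyridine, DMAP (cat.), rt, 4 h
Reagents that add atoms: acetic anhydride CC(=O)OC(C)=O
Why: Exhaustive DMAP-catalysed O-acylation converts both phenols into acetates cleanly.

**Step 14**
Reactants: 19 2-[4-(acetyloxy)-3-methoxyphenyl]-3,5,8-trimethoxy-4-oxo-4H-chromen-7-yl acetate
Product: 20 4-(7-hydroxy-3,5,8-trimethoxy-4-oxo-4H-chromen-2-yl)-2-methoxyphenyl acetate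
Conditions: PhSH (1.2 equiv), imidazole (0.3 equiv), NMP, 0 °C → rt, 2 h
Reagents that add atoms: none
Why: This acyl transfer (thiolysis) is chemoselective because the 7-acetate is the ester of the most acidic phenol, a vinylogous acid para to C4=O, so it is cleaved much faster than the 4'-acetate on the twisted guaiacyl B ring.

**Step 15**
Reactants: 20 4-(7-hydroxy-3,5,8-trimethoxy-4-oxo-4H-chromen-2-yl)-2-methoxyphenyl acetate
Product: 21 2-methoxy-4-[3,5,8-trimethoxy-7-(3-methylbut-2-enyloxy)-4-oxo-4H-chromen-2-yl]phenyl acetate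
Conditions: prenol (1.5 equiv), PPh3 (1.5 equiv), DIAD (1.5 equiv), THF, 0 °C → rt, 3 h
Reagents that add atoms: 3-methylbut-2-en-1-ol CC(C)=CCO
Why: In this Mitsunobu etherification the acidic 7-OH displaces the primary allylic oxyphosphonium group by SN2 under neutral conditions, so the 4'-acetate neither cleaves nor migrates.

**Step 16**
Reactants: 21 2-methoxy-4-[3,5,8-trimethoxy-7-(3-methylbut-2-enyloxy)-4-oxo-4H-chromen-2-yl]phenyl acetate
Product: 22 4'-hydroxy-3,5,8,3'-tetramethoxy-7-prenyloxyflavone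
Conditions: K2CO3 (0.3 equiv), MeOH–THF, 0 °C → rt, 1 h; aq. NH4Cl
Reagents that add atoms: none
Why: Base-catalysed transesterification (Zemplén-type methanolysis) removes the aryl acetate under conditions to which the prenyl ether, the methyl ethers and the chromone are inert.

**Compound list**
1 | 2,4,6-trimethoxybenzaldehyde | COc1cc(OC)c(C=O)c(OC)c1 | starting material
2 | 2,6-dihydroxy-4-methoxybenzaldehyde | COc1cc(O)c(C=O)c(O)c1 | intermediate
3 | 2,6-bis(benzyloxy)-4-methoxybenzaldehyde | COc1cc(OCc2ccccc2)c(C=O)c(OCc2ccccc2)c1 | intermediate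
4 | 2,6-bis(benzyloxy)-4-methoxyphenyl formate | COc1cc(OCc2ccccc2)c(OC=O)c(OCc2ccccc2)c1 | intermediate
5 | 2,6-bis(benzyloxy)-4-methoxyphenol | COc1cc(OCc2ccccc2)c(O)c(OCc2ccccc2)c1 | intermediate
6 | 1,3-bis(benzyloxy)-2,5-dimethoxybenzene | COc1cc(OCc2ccccc2)c(OC)c(OCc2ccccc2)c1 | intermediate
7 | 2,5-dimethoxybenzene-1,3-diol (2,5-dimethoxyresorcinol) | COc1cc(O)c(OC)c(O)c1 | intermediate
8 | 1-(2,4-dihydroxy-3,6-dimethoxyphenyl)ethan-1-iminium chloride | CC(=[NH2+])c1c(O)c(OC)c(O)cc1OC.[Cl-] | intermediate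
9 | 1-(2,4-dihydroxy-3,6-dimethoxyphenyl)ethan-1-one | CC(=O)c1c(O)c(OC)c(O)cc1OC | intermediate
10 | 1-[4-(benzyloxy)-2-hydroxy-3,6-dimethoxyphenyl]ethan-1-one | CC(=O)c1c(O)c(OC)c(OCc2ccccc2)cc1OC | intermediate
11 | 4-(benzyloxy)-3-methoxybenzaldehyde (O-benzylvanillin) | COc1cc(C=O)ccc1OCc1ccccc1 | starting material
12 | (±)-3-[4-(benzyloxy)-3-methoxyphenyl]-1-[4-(benzyloxy)-2-hydroxy-3,6-dimethoxyphenyl]-3-hydroxypropan-1-one (racemic) | COc1cc(C(O)CC(=O)c2c(O)c(OC)c(OCc3ccccc3)cc2OC)ccc1OCc1ccccc1 | intermediate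
13 | (E)-3-[4-(benzyloxy)-3-methoxyphenyl]-1-[4-(benzyloxy)-2-hydroxy-3,6-dimethoxyphenyl]prop-2-en-1-one | COc1cc(/C=C/C(=O)c2c(O)c(OC)c(OCc3ccccc3)cc2OC)ccc1OCc1ccccc1 | intermediate
14 | 7-(benzyloxy)-2-[4-(benzyloxy)-3-methoxyphenyl]-5,8-dimethoxy-4H-chromen-4-one | COc1cc(-c2cc(=O)c3c(OC)cc(OCc4ccccc4)c(OC)c3o2)ccc1OCc1ccccc1 | intermediate
15 | (±)-2,3-epoxide of 14 (cis-fused oxirane across C2–C3; racemic, one enantiomer drawn) | COc1cc([C@]23Oc4c(OC)c(OCc5ccccc5)cc(OC)c4C(=O)[C@H]2O3)ccc1OCc1ccccc1 | intermediate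
16 | 7-(benzyloxy)-2-[4-(benzyloxy)-3-methoxyphenyl]-3-hydroxy-5,8-dimethoxy-4H-chromen-4-one | COc1cc(-c2oc3c(OC)c(OCc4ccccc4)cc(OC)c3c(=O)c2O)ccc1OCc1ccccc1 | intermediate
17 | 7-(benzyloxy)-2-[4-(benzyloxy)-3-methoxyphenyl]-3,5,8-trimethoxy-4H-chromen-4-one | COc1cc(-c2oc3c(OC)c(OCc4ccccc4)cc(OC)c3c(=O)c2OC)ccc1OCc1ccccc1 | intermediate
18 | 7-hydroxy-2-(4-hydroxy-3-methoxyphenyl)-3,5,8-trimethoxy-4H-chromen-4-one | COc1cc(-c2oc3c(OC)c(O)cc(OC)c3c(=O)c2OC)ccc1O | intermediate
19 | 2-[4-(acetyloxy)-3-methoxyphenyl]-3,5,8-trimethoxy-4-oxo-4H-chromen-7-yl acetate | COc1cc(-c2oc3c(OC)c(OC(C)=O)cc(OC)c3c(=O)c2OC)ccc1OC(C)=O | intermediate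
20 | 4-(7-hydroxy-3,5,8-trimethoxy-4-oxo-4H-chromen-2-yl)-2-methoxyphenyl acetate | COc1cc(-c2oc3c(OC)c(O)cc(OC)c3c(=O)c2OC)ccc1OC(C)=O | intermediate
21 | 2-methoxy-4-[3,5,8-trimethoxy-7-(3-methylbut-2-enyloxy)-4-oxo-4H-chromen-2-yl]phenyl acetate | COc1cc(-c2oc3c(OC)c(OCC=C(C)C)cc(OC)c3c(=O)c2OC)ccc1OC(C)=O | intermediate
22 | 4'-hydroxy-3,5,8,3'-tetramethoxy-7-prenyloxyflavone (achiral) | COc1cc(-c2oc3c(OC)c(OCC=C(C)C)cc(OC)c3c(=O)c2OC)ccc1O | target

**Total step count:** 16.
**Longest linear sequence:** 16 steps (1 → 22); compound 11 is purchased.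

**Steps most likely to fail**

Step 1: the second ortho-demethylation may stall at the mono-phenol, or forcing it may begin to attack the para methoxy group. The fallback sets out from 1 and comes back at 2. All three methyl ethers are removed with BBr3 (4 equiv, CH2Cl2, −78 °C → rt) to give 2,4,6-trihydroxybenzaldehyde F1. The selectivity problem is then reversed: the 4-OH is the only hydroxyl not chelated to the formyl group and is the most acidic. One equivalent each of MeI and K2CO3 in DMF at rt therefore methylates it alone and delivers 2.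

Step 10: DMDO epoxidation of the flavone may be slow or incomplete, or may be accompanied by oxidation of the benzylic positions or the electron-rich A ring. The fallback sets out from 14 and comes back at 16. It replaces electrophilic oxidation with an anionic sequence. LDA (1.3 equiv, THF, −78 °C) removes the vinylic H-3 to give the 3-lithioflavone F2. B(OMe)3 traps this as the dimethyl flavon-3-ylboronate F3. H2O2/AcOH (0 °C → rt) then oxidises the C–B bond with 1,2-migration to give flavonol 16.

Step 14: the flanking 8-OMe group may slow thiolysis of the 7-acetate enough to erode the 7- versus 4'-selectivity. The fallback sets out from 18 and comes back at 22, bypassing 19, 20 and 21. It uses the ionisation equilibrium instead of acyl-transfer rates. With prenyl bromide (1.0 equiv) and K2CO3 (1.0 equiv) in DMF at rt, only the more acidic 7-OH is present as phenoxide, and it is O-alkylated directly. The minor 4'-ether and the bis-ether are removed by chromatography. This fallback makes no new compound (F0).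

**Further compounds**
F1 | step 1 | 2,4,6-trihydroxybenzaldehyde | O=Cc1c(O)cc(O)cc1O
F2 | step 10 | 7-(benzyloxy)-2-[4-(benzyloxy)-3-methoxyphenyl]-3-lithio-5,8-dimethoxy-4H-chromen-4-one | [Li]c1c(-c2ccc(OCc3ccccc3)c(OC)c2)oc2c(OC)c(OCc3ccccc3)cc(OC)c2c1=O
F3 | step 10 | dimethyl {7-(benzyloxy)-2-[4-(benzyloxy)-3-methoxyphenyl]-5,8-dimethoxy-4-oxo-4H-chromen-3-yl}boronate | COB(OC)c1c(-c2ccc(OCc3ccccc3)c(OC)c2)oc2c(OC)c(OCc3ccccc3)cc(OC)c2c1=O
F0 | step 14 | none | none
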